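The 14-membered carbocycle is opened between its two adjacent oxygen-bearing ring carbons, C11 (the CH carrying the acetate) and C12 (the methyl-bearing carbon carrying the lactone oxygen), whose cis 1,2-diol relationship is a pinacol retron. One reductive coupling of a C12 methyl ketone with a C11 aldehyde by low-valent titanium forms the C11–C12 bond, closes the macrocycle and creates both carbinol centres. Its precursor is an open-chain keto aldehyde that already holds C1 (from (S)-limonene), the silyl-protected 3R carbinol, the E-C4=C5 and Z-C7=C8 alkenes and C16 as a PMB ether. The seven-membered α-methylene lactone ring is closed last onto the C12 hydroxyl.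

Key step: step 12

Numbering: cembrane numbering is used for the ring compounds and kept for the open-chain (11,12-seco) ones. C1 is the CH bearing C15 (C16 = CH2O or C=O carbon, C17 = exocyclic CH2); C3 is the carbinol; C4(Me)=C5; C7=C8(Me); C11; C12(Me); C13; C14.

Remark: the target is read as (1S,3R,4E,7Z,11R,12S). The C11 and C12 oxygens are cis on the 14-membered ring, and C1 maps onto the stereocentre of (S)-limonene without change of descriptor. C11 is carried as a diethyl acetal (from purchased acrolein diethyl acetal), so the aldehyde is released directly before the coupling and no selective desilylation is needed. Prop-1-ynylmagnesium bromide is used as the purchased THF solution.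

Step 1
Reactants: 1 but-2-yn-1-ol
Product: 3 (Z)-3-iodobut-2-en-1-ol, via cyclic alkenylaluminate 2 (not isolated)
Conditions: NaAlH2(OCH2CH2OMe)2 (Red-Al), THF, 0 °C to rt; then I2, −78 °C to 0 °C
Reagents that add atoms: iodine, [I][I]
Why: Hydroxyl-directed trans-hydroalumination of the propargylic alcohol places aluminium on C3 cis to the CH2O group in a five-membered aluminate, and iodinolysis with retention gives the Z-iodide that later becomes the Z-C7=C8 alkene.

Step 2
Reactants: 4 acrolein diethyl acetal; 3 (Z)-3-iodobut-2-en-1-ol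
Product: 6 (Z)-6,6-diethoxy-3-methylhex-2-en-1-ol, via alkylborane 5 (not isolated)
Conditions: 4, 9-BBN, THF, 0 °C to rt; then 3, PdCl2(dppf) (5 mol%), AsPh3, Cs2CO3, DMF/H2O, rt
Reagents that add atoms: none
Why: Anti-Markovnikov hydroboration gives the primary alkylborane, and the B-alkyl Suzuki–Miyaura coupling keeps the geometry of the vinyl iodide, so C9 ends up cis to C6 across C7=C8.

Step 3
Reactants: 6 (Z)-6,6-diethoxy-3-methylhex-2-en-1-ol
Product: 8 (Z)-1-bromo-6,6-diethoxy-3-methylhex-2-ene, via allylic mesylate 7 (not isolated)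
Conditions: MsCl, Et3N, THF, −40 °C; then LiBr, 0 °C
Reagents that add atoms: lithium bromide, [Li+].[Br-]
Why: Mesylation followed by SN2 displacement with bromide under cold, non-acidic conditions should give the primary allylic bromide without allylic transposition, loss of the Z geometry or damage to the acetal.

Step 4
Reactants: 8 (Z)-1-bromo-6,6-diethoxy-3-methylhex-2-ene; 9 prop-1-ynylmagnesium bromide
Product: 10 (Z)-9,9-diethoxy-6-methylnon-5-en-2-yne
Conditions: CuI (10 mol%), THF, −20 °C to rt
Reagents that add atoms: none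
Why: Copper-catalysed coupling of an alkynyl Grignard reagent with a primary allylic bromide takes place at the unhindered α-carbon (attack at the γ-carbon would build a quaternary centre) and should give the skipped enyne with the Z alkene intact.

Step 5
Reactants: 11 (S)-limonene
Product: 14 2-[(1S)-4-methylcyclohex-3-en-1-yl]prop-2-en-1-ol, via allyllithium 12 (not isolated), via allylboronate 13 (not isolated)
Conditions: n-BuLi, TMEDA, hexane, rt; B(OMe)3, THF, −78 °C to rt; H2O2, aq NaOH, 0 °C
Reagents that add atoms: hydrogen peroxide, OO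
Why: Allylic lithiation of limonene occurs at the isopropenyl methyl group to give an allyl anion with two equivalent CH2 termini, and borylation followed by oxidation converts it into the primary allylic alcohol while the ring stereocentre is not involved.

Step 6
Reactants: 14 2-[(1S)-4-methylcyclohex-3-en-1-yl]prop-2-en-1-ol
Product: 16 (4S)-4-[3-(4-methoxybenzyloxy)prop-1-en-2-yl]-1-methylcyclohex-1-ene, via sodium alkoxide 15 (not isolated)
Conditions: NaH, THF/DMF, 0 °C; then PMBCl, Bu4NI (5 mol%), rt
Reagents that add atoms: 4-methoxybenzyl chloride, COc1ccc(CCl)cc1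
Why: Williamson etherification of the alkoxide with the benzylic chloride installs a C16 ether that withstands every step up to its oxidative removal in step 14.

Step 7
Reactants: 16 (4S)-4-[3-(4-methoxybenzyloxy)prop-1-en-2-yl]-1-methylcyclohex-1-ene
Product: 17 (4S)-4-[3-(4-methoxybenzyloxy)prop-1-en-2-yl]-1-methyl-7-oxabicyclo[4.1.0]heptane (both oxirane diastereomers)
Conditions: mCPBA, NaHCO3, CH2Cl2, 0 °C
Reagents that add atoms: 3-chloroperoxybenzoic acid, OOC(=O)c1cccc(Cl)c1
Why: Prilezhaev epoxidation selects the electron-rich trisubstituted ring alkene over the 1,1-disubstituted alkene that is deactivated by its allylic ether, and the two oxirane centres may form as a mixture because both carbons become carbonyl groups in step 8.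

Step 8
Reactants: 17 (4S)-4-[3-(4-methoxybenzyloxy)prop-1-en-2-yl]-1-methyl-7-oxabicyclo[4.1.0]heptane
Product: 19 (3S)-3-[3-(4-methoxybenzyloxy)prop-1-en-2-yl]-6-oxoheptanal, via vicinal diol 18 (not isolated)
Conditions: H5IO6, THF/H2O, 0 °C to rt
Reagents that add atoms: water, O
Why: Acid-promoted epoxide hydrolysis and periodate glycol cleavage (Malaprade reaction) open the ring to the C12 methyl ketone and the C3 aldehyde, and the C1 stereocentre is β to the aldehyde and cannot epimerise.

Step 9
Reactants: 10 (Z)-9,9-diethoxy-6-methylnon-5-en-2-yne; 19 (3S)-3-[3-(4-methoxybenzyloxy)prop-1-en-2-yl]-6-oxoheptanal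
Product: 22 (1S,3R,4E,7Z)-11,11-diethoxy-3-hydroxy-16-(4-methoxybenzyloxy)-11,12-secocembra-4,7,15(17)-trien-12-one, via alkenylzirconocene 20 (not isolated), via alkenylzinc 21 (not isolated)
Conditions: 10, Cp2Zr(H)Cl, THF, 45 °C; toluene, filter; Me2Zn, −65 °C; (−)-MIB (10 mol%), 19, −30 to 0 °C
Reagents that add atoms: none
Why: syn-Hydrozirconation under equilibrating conditions places zirconium on the methyl-bearing alkyne carbon (E-alkenyl, future C4), transmetalation to zinc and amino-alcohol-catalysed alkenylzinc addition to the aldehyde then form the C3–C4 bond, with the (2S)-(−)-3-exo-morpholinoisoborneol–zinc catalyst directing attack to the Si face to set 3R while the methyl ketone and the acetal do not react with the organozinc.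

Step 10
Reactants: 22 (1S,3R,4E,7Z)-11,11-diethoxy-3-hydroxy-16-(4-methoxybenzyloxy)-11,12-secocembra-4,7,15(17)-trien-12-one
Product: 23 (1S,3R,4E,7Z)-3-(tert-butyldimethylsilyloxy)-11,11-diethoxy-16-(4-methoxybenzyloxy)-11,12-secocembra-4,7,15(17)-trien-12-one
Conditions: TBSCl, imidazole, DMAP (5 mol%), DMF, rt
Reagents that add atoms: tert-butyldimethylsilyl chloride, CC(C)(C)[Si](C)(C)Cl
Why: Imidazole-mediated silylation protects the C3 allylic alcohol, and the silyl chloride is used because a silyl triflate would ionise the diethyl acetal.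

Step 11
Reactants: 23 (1S,3R,4E,7Z)-3-(tert-butyldimethylsilyloxy)-11,11-diethoxy-16-(4-methoxybenzyloxy)-11,12-secocembra-4,7,15(17)-trien-12-one
Product: 24 (4Z,7E,9R,11S)-9-(tert-butyldimethylsilyloxy)-11-[3-(4-methoxybenzyloxy)prop-1-en-2-yl]-4,8-dimethyl-14-oxopentadeca-4,7-dienal (seco keto aldehyde)
Conditions: PPTS (10 mol%), acetone/H2O, 40 °C
Reagents that add atoms: water, O
Why: Mild acid-catalysed hydrolysis of the acyclic acetal releases the C11 aldehyde as the last operation before the coupling and should leave the secondary TBS ether, the PMB ether, the skipped diene and the ketone untouched.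

Step 12
Reactants: 24 seco keto aldehyde (C12 methyl ketone, C11 aldehyde)
Product: 26 (1S,3R,4E,7Z,11R,12S)-3-(tert-butyldimethylsilyloxy)-16-(4-methoxybenzyloxy)cembra-4,7,15(17)-triene-11,12-diol, via titanium diolate 25 (not isolated)
Conditions: TiCl3(DME)1.5, Zn–Cu couple, DME, reflux 2 h; then 24 in DME by syringe pump over 30 h, 25 °C (final 2 mM); aq K2CO3
Reagents that add atoms: none
Why: Low-valent titanium made from TiCl3 and the Zn–Cu couple transfers one electron to each carbonyl group, and the two titanium-bound ketyl radicals at C11 and C12 combine on the metal to the titanium diolate 25, which is not deoxygenated at 25 °C and is hydrolysed to the diol on basic work-up. The closest known reaction type is the McMurry-type intramolecular keto–aldehyde pinacol coupling used to close 14-membered carbocyclic 1,2-diols. The 14-membered ring closes end to end by union of the two ketyl carbons, an electron-transfer process that joins two electrophilic carbons as no polar addition could, and slow addition at high dilution together with the chain turn imposed by the Z-C7=C8 and E-C4=C5 alkenes should favour ring closure over oligomerisation. C12 is set by the ketone face that the folded chain presents, biased by the C1 stereocentre (separated from it by C13 and C14), whose branched substituent should stay on the outside of the forming ring, and C11 is set relative to C12 by the titanium bridge that holds both oxygens on the same side while the bond forms. The step needs chemoselectivity, which the substrate provides because the silyl ether, the PMB ether and the alkenes are inert to the reagent, and it needs the cis (11R,12S) isomer out of four possible diols; cis/trans control is the least secured element for a ring of this size, so the C11 epimer is given a defined way back to 26 in the fallback.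

Step 13
Reactants: 26 (1S,3R,4E,7Z,11R,12S)-3-(tert-butyldimethylsilyloxy)-16-(4-methoxybenzyloxy)cembra-4,7,15(17)-triene-11,12-diol
Product: 27 (1S,3R,4E,7Z,11R,12S)-11-acetoxy-3-(tert-butyldimethylsilyloxy)-16-(4-methoxybenzyloxy)cembra-4,7,15(17)-trien-12-ol
Conditions: Ac2O, pyridine, DMAP (5 mol%), CH2Cl2, 0 °C to rt
Reagents that add atoms: acetic anhydride, CC(=O)OC(C)=O
Why: Nucleophile-catalysed acylation should be selective for the secondary C11 hydroxyl because the tertiary C12 hydroxyl is far more hindered.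

Step 14
Reactants: 27 (1S,3R,4E,7Z,11R,12S)-11-acetoxy-3-(tert-butyldimethylsilyloxy)-16-(4-methoxybenzyloxy)cembra-4,7,15(17)-trien-12-ol
Product: 28 (1S,3R,4E,7Z,11R,12S)-11-acetoxy-3-(tert-butyldimethylsilyloxy)cembra-4,7,15(17)-triene-12,16-diol
Conditions: DDQ, CH2Cl2/pH 7 buffer, 0 °C
Reagents that add atoms: none
Why: Oxidative PMB cleavage by DDQ (hydride abstraction from the electron-rich benzylic position and hydrolysis of the resulting oxocarbenium ion) frees the C16 allylic alcohol while the acetate, the TBS ether and the tertiary alcohol remain.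

Step 15
Reactants: 28 (1S,3R,4E,7Z,11R,12S)-11-acetoxy-3-(tert-butyldimethylsilyloxy)cembra-4,7,15(17)-triene-12,16-diol
Product: 29 (1S,3R,4E,7Z,11R,12S)-11-acetoxy-3-(tert-butyldimethylsilyloxy)-12-hydroxycembra-4,7,15(17)-trien-16-al
Conditions: Dess–Martin periodinane, NaHCO3, CH2Cl2, 0 °C to rt
Reagents that add atoms: none
Why: Dess–Martin oxidation converts the primary allylic alcohol into the 2-substituted acrolein without touching the tertiary hydroxyl, and the bicarbonate buffer guards against migration of the exocyclic double bond.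

Step 16
Reactants: 29 (1S,3R,4E,7Z,11R,12S)-11-acetoxy-3-(tert-butyldimethylsilyloxy)-12-hydroxycembra-4,7,15(17)-trien-16-al
Product: 30 (1S,3R,4E,7Z,11R,12S)-11-acetoxy-3-(tert-butyldimethylsilyloxy)-12-hydroxycembra-4,7,15(17)-trien-16-oic acid
Conditions: NaClO2, NaH2PO4, 2-methylbut-2-ene, t-BuOH/H2O, 0 °C to rt
Reagents that add atoms: sodium chlorite, [Na+].[O-]Cl=O
Why: Pinnick oxidation with an alkene scavenger for hypochlorous acid takes the enal to the acrylic acid without attacking the trisubstituted alkenes.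

Step 17
Reactants: 30 (1S,3R,4E,7Z,11R,12S)-11-acetoxy-3-(tert-butyldimethylsilyloxy)-12-hydroxycembra-4,7,15(17)-trien-16-oic acid
Product: 32 (1S,3R,4E,7Z,11R,12S)-11-acetoxy-3-(tert-butyldimethylsilyloxy)cembra-4,7,15(17)-trien-16,12-olide, via mixed anhydride 31 (not isolated)
Conditions: MNBA, DMAP, toluene (2 mM, slow addition), rt to 50 °C
Reagents that add atoms: none
Why: In this Shiina lactonisation the acid is activated as its mixed anhydride with 2-methyl-6-nitrobenzoic acid and DMAP passes the acyl group to the C12 hydroxyl, closing the seven-membered lactone; C11 is blocked as the acetate so only the tertiary hydroxyl can cyclise, and C12 keeps its configuration because its C–O bond is not broken.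

Step 18
Reactants: 32 (1S,3R,4E,7Z,11R,12S)-11-acetoxy-3-(tert-butyldimethylsilyloxy)cembra-4,7,15(17)-trien-16,12-olide
Product: 33 (1S,3R,4E,7Z,11R,12S)-11-acetoxy-3-hydroxycembra-4,7,15(17)-trien-16,12-olide (CNP0130972.7)
Conditions: HF·pyridine, pyridine, THF, 0 °C to rt
Reagents that add atoms: none
Why: Buffered HF·pyridine removes the secondary TBS group by Si–F bond formation and should spare the acetate and the α-methylene lactone, which a basic fluoride source could attack.

Compound list

1 | but-2-yn-1-ol | CC#CCO | starting material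
2 | sodium cyclic alkenylaluminate from 1 (aluminium on C3, cis to the CH2O group) | CC1=CCO[Al-]1(OCCOC)OCCOC.[Na+] | intermediate
3 | (Z)-3-iodobut-2-en-1-ol | I/C(C)=C\CO | intermediate
4 | acrolein diethyl acetal (3,3-diethoxyprop-1-ene) | C=CC(OCC)OCC | starting material
5 | 9-(3,3-diethoxypropyl)-9-borabicyclo[3.3.1]nonane | CCOC(CCB1C2CCCC1CCC2)OCC | intermediate
6 | (Z)-6,6-diethoxy-3-methylhex-2-en-1-ol | OC/C=C(/C)CCC(OCC)OCC | intermediate
7 | (Z)-6,6-diethoxy-3-methylhex-2-en-1-yl methanesulfonate | CS(=O)(=O)OC/C=C(/C)CCC(OCC)OCC | intermediate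
8 | (Z)-1-bromo-6,6-diethoxy-3-methylhex-2-ene | BrC/C=C(/C)CCC(OCC)OCC | intermediate
9 | prop-1-ynylmagnesium bromide | CC#C[Mg]Br | starting material
10 | (Z)-9,9-diethoxy-6-methylnon-5-en-2-yne | CC#CC/C=C(/C)CCC(OCC)OCC | intermediate
11 | (S)-limonene | CC1=CC[C@H](CC1)C(=C)C | starting material
12 | 10-lithio-(S)-limonene (2-substituted allyllithium) | CC1=CC[C@H](CC1)C(=C)C[Li] | intermediate
13 | dimethyl {2-[(1S)-4-methylcyclohex-3-en-1-yl]prop-2-en-1-yl}boronate | CC1=CC[C@H](CC1)C(=C)CB(OC)OC | intermediate
14 | 2-[(1S)-4-methylcyclohex-3-en-1-yl]prop-2-en-1-ol | CC1=CC[C@H](CC1)C(=C)CO | intermediate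
15 | sodium 2-[(1S)-4-methylcyclohex-3-en-1-yl]prop-2-en-1-olate | CC1=CC[C@H](CC1)C(=C)C[O-].[Na+] | intermediate
16 | (4S)-4-[3-(4-methoxybenzyloxy)prop-1-en-2-yl]-1-methylcyclohex-1-ene | CC1=CC[C@H](CC1)C(=C)COCc2ccc(OC)cc2 | intermediate
17 | (4S)-4-[3-(4-methoxybenzyloxy)prop-1-en-2-yl]-1-methyl-7-oxabicyclo[4.1.0]heptane, both oxirane diastereomers | CC12OC1C[C@H](CC2)C(=C)COCc3ccc(OC)cc3 | intermediate
18 | (4S)-4-[3-(4-methoxybenzyloxy)prop-1-en-2-yl]-1-methylcyclohexane-1,2-diol, diastereomer mixture | CC1(O)C(O)C[C@H](CC1)C(=C)COCc2ccc(OC)cc2 | intermediate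
19 | (3S)-3-[3-(4-methoxybenzyloxy)prop-1-en-2-yl]-6-oxoheptanal | CC(=O)CC[C@H](C(=C)COCc1ccc(OC)cc1)CC=O | intermediate
20 | chloro[(2E,5Z)-9,9-diethoxy-6-methylnona-2,5-dien-2-yl]zirconocene | Cl[Zr](C1C=CC=C1)(C1C=CC=C1)/C(C)=C/C/C=C(/C)CCC(OCC)OCC | intermediate
21 | [(2E,5Z)-9,9-diethoxy-6-methylnona-2,5-dien-2-yl](methyl)zinc | C[Zn]/C(C)=C/C/C=C(/C)CCC(OCC)OCC | intermediate
22 | (1S,3R,4E,7Z)-11,11-diethoxy-3-hydroxy-16-(4-methoxybenzyloxy)-11,12-secocembra-4,7,15(17)-trien-12-one | CC(=O)CC[C@H](C(=C)COCc1ccc(OC)cc1)C[C@@H](O)/C(C)=C/C/C=C(/C)CCC(OCC)OCC | intermediate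
23 | (1S,3R,4E,7Z)-3-(tert-butyldimethylsilyloxy)-11,11-diethoxy-16-(4-methoxybenzyloxy)-11,12-secocembra-4,7,15(17)-trien-12-one | CC(=O)CC[C@H](C(=C)COCc1ccc(OC)cc1)C[C@@H](O[Si](C)(C)C(C)(C)C)/C(C)=C/C/C=C(/C)CCC(OCC)OCC | intermediate
24 | (4Z,7E,9R,11S)-9-(tert-butyldimethylsilyloxy)-11-[3-(4-methoxybenzyloxy)prop-1-en-2-yl]-4,8-dimethyl-14-oxopentadeca-4,7-dienal (seco keto aldehyde; 1S,3R in cembrane numbering) | CC(=O)CC[C@H](C(=C)COCc1ccc(OC)cc1)C[C@@H](O[Si](C)(C)C(C)(C)C)/C(C)=C/C/C=C(/C)CCC=O | intermediate
25 | dichlorotitanium 11,12-diolate of 26 (tetravalent titanium bridging the C11 and C12 oxygens) | C[C@]12CC[C@H](C(=C)COCc3ccc(OC)cc3)C[C@@H](O[Si](C)(C)C(C)(C)C)/C(C)=C/C/C=C(/C)CC[C@H]1O[Ti](Cl)(Cl)O2 | intermediate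
26 | (1S,3R,4E,7Z,11R,12S)-3-(tert-butyldimethylsilyloxy)-16-(4-methoxybenzyloxy)cembra-4,7,15(17)-triene-11,12-diol (cis-diol) | C[C@]1(O)CC[C@H](C(=C)COCc2ccc(OC)cc2)C[C@@H](O[Si](C)(C)C(C)(C)C)/C(C)=C/C/C=C(/C)CC[C@H]1O | intermediate
27 | (1S,3R,4E,7Z,11R,12S)-11-acetoxy-3-(tert-butyldimethylsilyloxy)-16-(4-methoxybenzyloxy)cembra-4,7,15(17)-trien-12-ol | C[C@]1(O)CC[C@H](C(=C)COCc2ccc(OC)cc2)C[C@@H](O[Si](C)(C)C(C)(C)C)/C(C)=C/C/C=C(/C)CC[C@H]1OC(C)=O | intermediate
28 | (1S,3R,4E,7Z,11R,12S)-11-acetoxy-3-(tert-butyldimethylsilyloxy)cembra-4,7,15(17)-triene-12,16-diol | C[C@]1(O)CC[C@H](C(=C)CO)C[C@@H](O[Si](C)(C)C(C)(C)C)/C(C)=C/C/C=C(/C)CC[C@H]1OC(C)=O | intermediate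
29 | (1S,3R,4E,7Z,11R,12S)-11-acetoxy-3-(tert-butyldimethylsilyloxy)-12-hydroxycembra-4,7,15(17)-trien-16-al | C[C@]1(O)CC[C@H](C(=C)C=O)C[C@@H](O[Si](C)(C)C(C)(C)C)/C(C)=C/C/C=C(/C)CC[C@H]1OC(C)=O | intermediate
30 | (1S,3R,4E,7Z,11R,12S)-11-acetoxy-3-(tert-butyldimethylsilyloxy)-12-hydroxycembra-4,7,15(17)-trien-16-oic acid | C[C@]1(O)CC[C@H](C(=C)C(=O)O)C[C@@H](O[Si](C)(C)C(C)(C)C)/C(C)=C/C/C=C(/C)CC[C@H]1OC(C)=O | intermediate
31 | mixed anhydride of 30 with 2-methyl-6-nitrobenzoic acid | C[C@]1(O)CC[C@H](C(=C)C(=O)OC(=O)c2c(C)cccc2[N+](=O)[O-])C[C@@H](O[Si](C)(C)C(C)(C)C)/C(C)=C/C/C=C(/C)CC[C@H]1OC(C)=O | intermediate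
32 | (1S,3R,4E,7Z,11R,12S)-11-acetoxy-3-(tert-butyldimethylsilyloxy)cembra-4,7,15(17)-trien-16,12-olide | C=C1C(=O)O[C@@]2(C)CC[C@H]1C[C@@H](O[Si](C)(C)C(C)(C)C)/C(C)=C/C/C=C(/C)CC[C@H]2OC(C)=O | intermediate
33 | (1S,3R,4E,7Z,11R,12S)-11-acetoxy-3-hydroxycembra-4,7,15(17)-trien-16,12-olide (CNP0130972.7) | C=C1C(=O)O[C@@]2(C)CC[C@H]1C[C@@H](O)/C(C)=C/C/C=C(/C)CC[C@H]2OC(C)=O | target

Total step count: 18 steps.

Longest linear sequence: 14 steps (steps 5–18 from (S)-limonene; the branch from but-2-yn-1-ol, steps 1–4 and 9–18, is equally long).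

Steps most likely to fail

1. Step 12 (key step). The ring may close with the two oxygens trans, because pinacol couplings that form large rings are not reliably cis-selective, and intermolecular coupling may compete if the addition is too fast. Only C11 can be corrected afterwards, so facial selectivity at the C12 ketone is the residual risk that the route accepts.
Fallback: it sets out from 24 and returns at 26. The coupling is run as in step 12 and the (1S,3R,4E,7Z,11S,12S) trans-diol F1 that forms beside 26 is collected. Buffered Dess–Martin oxidation of its secondary hydroxyl (the tertiary hydroxyl is inert and no glycol cleavage occurs) should give the (12S)-12-hydroxy-11-ketone F2. Reduction with Zn(BH4)2 in Et2O at −20 °C should then proceed through the five-membered zinc chelate between the C12 oxygen and the C11 carbonyl, with hydride entering from the peripheral face on the side of the C12 methyl group. This should give the cis-diol 26, so C11 is set by a chelation-controlled reduction and not by the coupling itself.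

2. Step 9. Achiral zirconium Lewis acids may promote an uncatalysed addition and erode facial selectivity at C3, and hydrozirconation of a methyl/primary-alkyl alkyne may not be fully regioselective.
Fallback: it sets out from 10 and 19 and returns at 22. Hydrozirconation of 10 (through 20) followed by iodinolysis should give (2E,5Z)-9,9-diethoxy-2-iodo-6-methylnona-2,5-diene F3, which can be freed from its regioisomer before use. A Nozaki–Hiyama–Kishi coupling of F3 with 19 (CrCl2, 1 mol% NiCl2, DMSO, rt) is aldehyde-selective and should give 22 together with its (3S) epimer F4. After chromatographic separation, F4 is inverted by a Mitsunobu reaction (4-nitrobenzoic acid, PPh3, DIAD) to the (3R) 4-nitrobenzoate F5, and methanolysis (K2CO3, MeOH) returns 22.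

3. Step 17. Acyl transfer to the hindered tertiary C12 hydroxyl may be slow, which would allow oligomerisation, conjugate addition of DMAP to the activated acrylate, or acetyl migration from O11 to O12 followed by closure onto C11.
Fallback: it sets out from 30 and returns at 32. The acid is converted with 2,2'-dipyridyl disulfide and PPh3 into the isolable S-(pyridin-2-yl) thioester F6, which is cyclised at high dilution with AgOTf in toluene (rt to 80 °C). Thiophilic silver activation delivers the acyl group to the C12 hydroxyl without a bulky acylpyridinium intermediate and without base, so the activation mode changes from nucleophilic catalysis of a mixed anhydride to metal-assisted thioester lactonisation.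

Further compounds

F1 | step 12 | (1S,3R,4E,7Z,11S,12S)-3-(tert-butyldimethylsilyloxy)-16-(4-methoxybenzyloxy)cembra-4,7,15(17)-triene-11,12-diol (trans-diol, C11 epimer of 26) | C[C@]1(O)CC[C@H](C(=C)COCc2ccc(OC)cc2)C[C@@H](O[Si](C)(C)C(C)(C)C)/C(C)=C/C/C=C(/C)CC[C@@H]1O
F2 | step 12 | (1S,3R,4E,7Z,12S)-3-(tert-butyldimethylsilyloxy)-12-hydroxy-16-(4-methoxybenzyloxy)cembra-4,7,15(17)-trien-11-one | C[C@]1(O)CC[C@H](C(=C)COCc2ccc(OC)cc2)C[C@@H](O[Si](C)(C)C(C)(C)C)/C(C)=C/C/C=C(/C)CCC1=O
F3 | step 9 | (2E,5Z)-9,9-diethoxy-2-iodo-6-methylnona-2,5-diene | I/C(C)=C/C/C=C(/C)CCC(OCC)OCC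
F4 | step 9 | (1S,3S,4E,7Z)-11,11-diethoxy-3-hydroxy-16-(4-methoxybenzyloxy)-11,12-secocembra-4,7,15(17)-trien-12-one (C3 epimer of 22) | CC(=O)CC[C@H](C(=C)COCc1ccc(OC)cc1)C[C@H](O)/C(C)=C/C/C=C(/C)CCC(OCC)OCC
F5 | step 9 | (1S,3R,4E,7Z)-11,11-diethoxy-16-(4-methoxybenzyloxy)-12-oxo-11,12-secocembra-4,7,15(17)-trien-3-yl 4-nitrobenzoate | CC(=O)CC[C@H](C(=C)COCc1ccc(OC)cc1)C[C@@H](OC(=O)c1ccc(cc1)[N+](=O)[O-])/C(C)=C/C/C=C(/C)CCC(OCC)OCC
F6 | step 17 | S-(pyridin-2-yl) (1S,3R,4E,7Z,11R,12S)-11-acetoxy-3-(tert-butyldimethylsilyloxy)-12-hydroxycembra-4,7,15(17)-triene-16-thioate | C[C@]1(O)CC[C@H](C(=C)C(=O)Sc2ccccn2)C[C@@H](O[Si](C)(C)C(C)(C)C)/C(C)=C/C/C=C(/C)CC[C@H]1OC(C)=O
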